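At early times in both flasks the impurity meets the free catalyst while the solid reagent goes into solution as partner.

    partner + catalyst intermediate A ⇌ catalyst intermediate B (K1 = 1.68 L mol⁻¹, k1 = 30.8 L mol⁻¹ s⁻¹)
    substrate + free catalyst ⇌ catalyst intermediate A (K2 = 0.881 L mol⁻¹, k2 = 1.39 L mol⁻¹ s⁻¹)
    free catalyst + impurity → spent catalyst (k3 = 425 L mol⁻¹ s⁻¹)
    solid reagent ⇌ partner, rate k4*(cs4 - [partner]) while solid is left; crystals form when [partner] > cs4 (cs4 = 0.78 M, k4 = 0.191 s⁻¹)
    catalyst intermediate B → free catalyst + target (k5 = 0.419 s⁻¹)

in all of them: substrate 0.80 M; solid reagent 0.600 equiv; impurity 43 mM; time 6.0 min
- teal: free catalyst 10 mol%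
- green: free catalyst 20 mol%

- which of these there is most of at the end, counted by the substrate in it, teal (substrate / catalyst intermediate A / target / catalyst intermediate B)
- which of these there is most of at the end, counted by the substrate in it, green (substrate / catalyst intermediate A / target / catalyst intermediate B)
- how much there is at the end of the one of these that leads, in percent of the substrate charged: teal
- how much there is at the end of the one of these that leads, in percent of the substrate charged: green

The impurity captures free catalyst at 18.3 s⁻¹, faster than substrate binds it at 1.11 s⁻¹. It is therefore reckoned as consumed at once, one catalyst for each impurity, which leaves a working fraction of the catalyst charge of 46.2% in teal and 73.1% in green. Partner is the limiting reagent, and its charge of 0.600 equiv is the ceiling on target.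

Catalyst intermediate B returns to partner at 18.3 s⁻¹ and catalyst intermediate A returns to substrate at 1.58 s⁻¹, both faster than target is released at 0.419 s⁻¹, so both bindings are treated as equilibria. Partner then decays pseudo-first-order. Its lifetime is the inverse of the release constant times the binding constant of partner times the concentration of catalyst intermediate A. With substrate taken at what remains at the ceiling, catalyst intermediate A holds 22.0% of the working catalyst. The lifetime is 2.91 min in teal and 0.920 min in green.

Dissolving takes about 5.24 s, shorter than either lifetime, so two times remain: this lifetime and the run. Their ratio is 2.06 in teal and 6.52 in green. The ceiling times one minus the exponential of the negative ratio gives target at 52.4% in teal and 59.9% in green, so target leads substrate in each.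

The forecast names target for teal and target for green, at 53% (49% to 57%) and 59.5% (58% to 60%), starting from “The impurity kills catalyst far faster than substrate can bind it”. Its teal figure stands above the reckoned one.

The simulation gives target ahead in both flasks: 54.1% beside substrate at 44.8% in teal, and 59.9% beside 37.1% in green, each inside the forecast's range. With solid reagent at 0.525 equiv or 0.680 equiv, teal target has moved 6 points, which puts it outside that range.

In teal, partner falls from 17.5% of the substrate charge at 3.00 min to 5.85% at 6.00 min, which reads as a lifetime of 2.74 min beside the reckoned 2.91 min. For a flask like green but with 0.240 equiv of solid reagent, the same lifetime comes to 0.580 min, the run is 10.3 lifetimes long, and that flask ends with target at 24.0%.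

(Its constants come from no measurement.)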